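The readings come from a simulation with made-up constants, noise included.

I decide to read each flask off the south-east curve instead of fitting them one by one.

| flask | G | D | E | X | Q | temperature | remark | time |
|---|---|---|---|---|---|---|---|---|
| east | 0.073 M | 0.073 M | 0.052 M | 9.5 mM | 2.6 mM | 10 °C | run made earlier |  |
| south-east | 0.073 M | 0.073 M | 0.63 M | 9.5 mM | 2.6 mM | 25 °C | run made earlier |  |
| midnight | 0.073 M | 0.073 M | 0.500 M | 9.5 mM | 2.6 mM | 25 °C |  | 12 h |
| noon | 0.073 M | 0.073 M | 0.0400 M | 9.5 mM | 2.6 mM | 25 °C |  | 12 h |
| dusk | 0.073 M | 0.073 M | 0.161 M | 9.5 mM | 2.6 mM | 25 °C |  | 12 h |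
| winter | 0.073 M | 0.073 M | 0.300 M | 9.5 mM | 2.6 mM | 25 °C |  | 12 h |
| summer | 0.073 M | 0.073 M | 0.100 M | 9.5 mM | 2.6 mM | 25 °C |  | 12 h |

| run | time / h | L / % |
|---|---|---|
| east | 4.00 | 2.6 |
| east | 8.00 | 4.5 |
| east | 12.0 | 7.2 |
| east | 15.0 | 8.1 |
| east | 20.0 | 9.7 |
| east | 25.0 | 11.8 |
| south-east | 0.833 | 13.7 |
| south-east | 2.50 | 25.4 |
| south-east | 4.00 | 30.0 |
| south-east | 6.00 | 32.3 |
| south-east | 10.0 | 33.4 |
| south-east | 12.0 | 33.9 |

(scatter of a reading: 0.3 percentage points)

- X is single-handed; G and D are mirror images of each other, charged as a racemate, each of them at the stated concentration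

1. ranking by amount of L, in percent of the G and D together charged, from high to low, at 12 h (midnight / noon / dusk / winter / summer)
2. the amount of L, in percent of the G and D together charged of the flask you put first, at 12 h
3. the amount of L, in percent of the G and D together charged of the flask you put last, at 12 h

South-east makes L up to its first reading at a mean 0.164 h⁻¹ of the charge, and between its last readings at 0.00267 h⁻¹, so the mean rate falls, as read, by a factor of about 61.7. If the rate is first order in c_E and in c_G, one E goes per G or D, and nothing but L takes G, c_E can account for a factor of at most 1.30, and c_G for at most 3.11. That leaves a factor of about 15.3, which I give to X dying, so I read the stall near 33.9% as the end of the catalyst.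

East, with c_E 0.052 M, slows by a factor of just 1.76 in 25.0 h. I therefore let dying follow c_E as making does, though east is also colder. At one temperature, with the charges of G, D, X and Q held, L then depends on c_E times time, as long as c_E stays near its charge.

For midnight that gives 9.52 h on the E-clock, the south-east time with the same product of c_E and time. This lies just before the reading of 33.4% at 10.0 h. Noon reads 0.762 h, and south-east's first mean rate carried that far gives 12.5%; I expect less, because c_E falls in noon, where 0.0400 M of E stands against 0.146 M of G and D together.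

The forecast, “Assuming rate and decay both scale with E”, gives midnight > winter > dusk > summer > noon, with 33.6% (30.5% to 37%) and 11.1% (9.3% to 13.5%). My noon figure stands higher than its noon value.

The flasks give midnight > winter > dusk > summer > noon, with 33.7% and 9.54%.

    E + X + G → X + L (k = 77.6 M⁻² h⁻¹, Ea = 44.0 kJ mol⁻¹)
    G + Q ⇌ D + Q, rate k2*[Q]*[G] forward; the back reaction follows from the equilibrium constant (k = 577 M⁻¹ h⁻¹, Ea = 49.0 kJ mol⁻¹)
    E + X + D → X + J (k = 39.2 M⁻² h⁻¹, Ea = 48.0 kJ mol⁻¹)
    E + X → Z (k = 0.754 M⁻¹ h⁻¹, Ea = 79.0 kJ mol⁻¹)
    (constants at 25 °C)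

In midnight, L and J formed while X lasted: at 12.0 h X stood at 2.01% and Z at 98.0%, with E at 83% of its charge, and at 120 h L is 34.2%. In noon, X still stood at 78.9% at 12.0 h while E had fallen to 43% of its charge. Taking c_E midway between start and end, noon's E-clock reads 0.545 h, and south-east's first mean rate gives 8.94% against 9.54%. A flask like midnight with 0.20 M of E, which keeps 66% of its E, reads 3.15 h, between south-east's readings at 2.50 h and 4.00 h (25.4% and 30.0%), and gives 28.0%.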